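The route rests on cutting the C5–C6 bond of the diterpenyl chain (C1 = OCH2, ring A = the trimethylcyclohexene). The key step exploits the 1,5-diene seam C2=C3–C4–C5–C6=C7. C5 is a primary homoallylic sp3 carbon that can be released as a radical, and C6 is the CH end of the E-trisubstituted alkene. A nickel-electrocatalysed decarboxylative alkenylation joins two electrophilic carbons in the last step. One partner is an N-acyloxyphthalimide that already carries the linolenate and one extra carbon (lost as CO2). The other is the ring-A (E)-alkenyl iodide. Both alkene geometries are retained. The C1' stereocentre of ring A comes from a CBS reduction relayed by anti-SN2' substitution.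

Key step: step 12

Assumption: the epoxide stereocentre made in step 1 is left racemic, because step 4 destroys it.

Step 1
Reactants: 1 geranyl acetate
Product: 2 (2E)-6,7-epoxy-3,7-dimethyloct-2-en-1-yl acetate (racemic at the epoxide carbon)
Conditions: mCPBA (1.0 equiv), CH2Cl2, 0 °C
Reagents that add atoms: mCPBA (3-chloroperoxybenzoic acid), OOC(=O)c1cccc(Cl)c1
Why: Prilezhaev epoxidation is electrophilic, so the electron-rich terminal C6=C7 alkene should react well before the C2=C3 alkene that the allylic acetate deactivates; the new epoxide stereocentre forms racemic and is erased in step 4.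

Step 2
Reactants: 2 (2E)-6,7-epoxy-3,7-dimethyloct-2-en-1-yl acetate
Product: 3 (2E)-6,7-epoxy-3,7-dimethyloct-2-en-1-ol (6,7-epoxygeraniol)
Conditions: K2CO3 (0.2 equiv), MeOH, rt
Reagents that add atoms: none
Why: Carbonate-catalysed transesterification with methanol should free the primary allylic alcohol without opening the trisubstituted epoxide.

Step 3
Reactants: 3 6,7-epoxygeraniol; 4 α-linolenic acid, (9Z,12Z,15Z)-octadeca-9,12,15-trienoic acid
Product: 5 (2E)-6,7-epoxy-3,7-dimethyloct-2-en-1-yl (9Z,12Z,15Z)-octadeca-9,12,15-trienoate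
Conditions: N,N'-dicyclohexylcarbodiimide (1.1 equiv), 4-dimethylaminopyridine (DMAP, 0.1 equiv), CH2Cl2, 0 °C to rt
Reagents that add atoms: none
Why: Steglich esterification runs under near-neutral conditions that should spare the epoxide and leave the skipped Z,Z,Z-triene of 4 unisomerised.

Step 4
Reactants: 5 epoxygeranyl linolenate
Product: 6 (2E)-3-methyl-6-oxohex-2-en-1-yl (9Z,12Z,15Z)-octadeca-9,12,15-trienoate
Conditions: H5IO6 (1.2 equiv), THF/Et2O, 0 °C
Reagents that add atoms: none
Why: Periodic acid should hydrolyse the epoxide to the glycol and cleave it in the same flask (Malaprade glycol cleavage), an oxidation that touches neither isolated alkenes nor the allylic ester.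

Step 5
Reactants: 6 aldehyde
Product: 7 (4E)-4-methyl-6-[(9Z,12Z,15Z)-octadeca-9,12,15-trienoyloxy]hex-4-enoic acid
Conditions: NaClO2, NaH2PO4, 2-methyl-2-butene (large excess), t-BuOH/H2O, 0 °C to rt
Reagents that add atoms: sodium chlorite, [Na+].[O-]Cl=O
Why: Pinnick oxidation is specific for the aldehyde, and the large excess of 2-methyl-2-butene should trap the hypochlorous acid before it can add to the four alkenes of 6.

Step 6
Reactants: 7 acid; 8 N-hydroxyphthalimide
Product: 9 1,3-dioxoisoindolin-2-yl (4E)-4-methyl-6-[(9Z,12Z,15Z)-octadeca-9,12,15-trienoyloxy]hex-4-enoate (redox-active ester)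
Conditions: N,N'-diisopropylcarbodiimide (1.1 equiv), DMAP (0.1 equiv), CH2Cl2, rt
Reagents that add atoms: none
Why: Carbodiimide activation (Steglich type) should acylate the N–OH group of 8 under neutral conditions and give the redox-active ester without touching the allylic ester.

Step 7
Reactants: 10 2,4,4-trimethylcyclohex-2-en-1-one
Product: 11 (S)-2,4,4-trimethylcyclohex-2-en-1-ol
Conditions: (R)-2-methyl-CBS-oxazaborolidine [(3aR)-1-methyl-3,3-diphenyltetrahydro-1H,3H-pyrrolo[1,2-c][1,3,2]oxazaborole, 0.2 equiv], BH3·SMe2 (1.0 equiv), THF, −20 °C; aqueous work-up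
Reagents that add atoms: none
Why: Corey–Bakshi–Shibata reduction: the methyl-bearing alkenyl arm acts as the large substituent and the ring CH2 as the small one, so the (R)-catalyst should deliver hydride 1,2 to the face that gives the (S)-carbinol.

Step 8
Reactants: 11 (S)-2,4,4-trimethylcyclohex-2-en-1-ol; 12 picolinic acid (pyridine-2-carboxylic acid)
Product: 13 (S)-2,4,4-trimethylcyclohex-2-en-1-yl pyridine-2-carboxylate
Conditions: N,N'-dicyclohexylcarbodiimide (1.2 equiv), DMAP (0.1 equiv), CH2Cl2, rt
Reagents that add atoms: none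
Why: Steglich esterification leaves the C–O bond of the carbinol intact, so the (S) configuration is kept while a chelating leaving group is installed.

Step 9
Reactants: 13 (S)-allylic picolinate; 14 (4-bromobut-1-yn-1-yl)trimethylsilane
Product: 17 trimethyl{4-[(1S)-2,6,6-trimethylcyclohex-2-en-1-yl]but-1-yn-1-yl}silane, via Grignard reagent 15 (not isolated), via organocopper reagent 16 (not isolated)
Conditions: 14 (2 equiv), Mg, THF, rt; CuBr·SMe2 (2 equiv), THF, −40 °C; then 13, −40 to 0 °C; aq NH4Cl
Reagents that add atoms: none
Why: Copper-mediated anti-SN2' allylic substitution: MgBr2 chelated by the picolinoxy group activates it, copper should attack the alkene CH next to the gem-dimethyl carbon on the face opposite to the leaving group, and the (S) C–O stereocentre is thereby transposed into the (S) C–C stereocentre C1' while the ring alkene moves into its final position.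

Step 10
Reactants: 17 silylalkyne
Product: 18 (6S)-6-(but-3-yn-1-yl)-1,5,5-trimethylcyclohex-1-ene
Conditions: K2CO3 (0.2 equiv), MeOH, rt
Reagents that add atoms: none
Why: Methanolysis of the alkynyl C–Si bond (protodesilylation) is mild and should touch neither the ring alkene nor C1'.

Step 11
Reactants: 18 terminal alkyne
Product: 20 (6S)-6-[(3E)-4-iodo-3-methylbut-3-en-1-yl]-1,5,5-trimethylcyclohex-1-ene, via alkenylalane 19 (not isolated)
Conditions: AlMe3 (2.5 equiv), Cp2ZrCl2 (0.25 equiv), CH2Cl2, 0 °C to rt; then I2, THF, −30 °C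
Reagents that add atoms: trimethylaluminium, C[Al](C)C; iodine, [I][I]
Why: Negishi zirconium-catalysed carboalumination adds CH3 and Al syn across the terminal alkyne with Al on the terminal carbon, and iodinolysis with retention should give the E-alkenyl iodide, the trisubstituted ring alkene being inert.

Step 12
Reactants: 9 redox-active ester; 20 (E)-alkenyl iodide
Product: 21 (2E,6E)-3,7-dimethyl-9-[(1S)-2,6,6-trimethylcyclohex-2-en-1-yl]nona-2,6-dien-1-yl (9Z,12Z,15Z)-octadeca-9,12,15-trienoate (target)
Conditions: 9 (1.5 equiv), 20 (1.0 equiv), NiCl2·6H2O (20 mol %), 2,2'-bipyridine (20 mol %), AgNO3 (0.3 equiv, plated in situ on the cathode), LiCl, DMF, Mg anode, reticulated vitreous carbon cathode, undivided cell, constant current (about 3 F/mol), rt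
Reagents that add atoms: none
Why: Low-valent (bpy)nickel formed at the silver-coated cathode inserts into the C–I bond of 20 with retention to give a divalent alkenylnickel iodide, while one-electron reduction of the phthalimide unit of 9 (by the cathode or by monovalent nickel) triggers N–O cleavage and loss of CO2 and releases the primary homoallylic C5 radical. Capture of this radical gives a trivalent alkyl(alkenyl)nickel that reductively eliminates the C5–C6 bond, and the magnesium anode supplies the two electrons that the union of two electrophilic carbons requires. The closest known reaction type is the nickel-electrocatalytic decarboxylative alkenylation of redox-active esters with alkenyl iodides, which has been applied to this same CH2–CH=C(CH3) seam of acyclic terpenes. No ring is closed and no stereocentre is created; the remote C1' of ring A is untouched, and the E geometry at C6=C7 is inherited from 20 because the alkenylnickel species is configurationally stable. The step needs cross-coupling over homo-coupling, which the orthogonal activation modes secure (two-electron insertion for the sp2 iodide, one-electron fragmentation for the ester); it also needs chemoselectivity against the allylic linolenate and the bis-allylic C–H bonds, which should hold because insertion into the alkenyl iodide is much faster than ionisation of a 3,3-disubstituted allylic ester and because capture at nickel outruns intermolecular hydrogen abstraction. The E geometry at C2=C3 should survive because 3-exo closure of the C5 radical onto C3 is slow and reversible compared with capture.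

Compound list
1 | geranyl acetate, (2E)-3,7-dimethylocta-2,6-dien-1-yl acetate | CC(=O)OC/C=C(\C)CCC=C(C)C | starting material
2 | (2E)-6,7-epoxy-3,7-dimethyloct-2-en-1-yl acetate (racemic epoxide) | CC(=O)OC/C=C(\C)CCC1OC1(C)C | intermediate
3 | (2E)-6,7-epoxy-3,7-dimethyloct-2-en-1-ol (racemic epoxide) | OC/C=C(\C)CCC1OC1(C)C | intermediate
4 | α-linolenic acid, (9Z,12Z,15Z)-octadeca-9,12,15-trienoic acid | CC/C=C\C/C=C\C/C=C\CCCCCCCC(=O)O | starting material
5 | (2E)-6,7-epoxy-3,7-dimethyloct-2-en-1-yl (9Z,12Z,15Z)-octadeca-9,12,15-trienoate (racemic epoxide) | CC/C=C\C/C=C\C/C=C\CCCCCCCC(=O)OC/C=C(\C)CCC1OC1(C)C | intermediate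
6 | (2E)-3-methyl-6-oxohex-2-en-1-yl (9Z,12Z,15Z)-octadeca-9,12,15-trienoate | CC/C=C\C/C=C\C/C=C\CCCCCCCC(=O)OC/C=C(\C)CCC=O | intermediate
7 | (4E)-4-methyl-6-[(9Z,12Z,15Z)-octadeca-9,12,15-trienoyloxy]hex-4-enoic acid | CC/C=C\C/C=C\C/C=C\CCCCCCCC(=O)OC/C=C(\C)CCC(=O)O | intermediate
8 | N-hydroxyphthalimide | O=C1c2ccccc2C(=O)N1O | starting material
9 | 1,3-dioxoisoindolin-2-yl (4E)-4-methyl-6-[(9Z,12Z,15Z)-octadeca-9,12,15-trienoyloxy]hex-4-enoate | CC/C=C\C/C=C\C/C=C\CCCCCCCC(=O)OC/C=C(\C)CCC(=O)ON1C(=O)c2ccccc2C1=O | intermediate
10 | 2,4,4-trimethylcyclohex-2-en-1-one | CC1=CC(C)(C)CCC1=O | starting material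
11 | (S)-2,4,4-trimethylcyclohex-2-en-1-ol | O[C@H]1CCC(C)(C)C=C1C | intermediate
12 | picolinic acid (pyridine-2-carboxylic acid) | OC(=O)c1ccccn1 | starting material
13 | (S)-2,4,4-trimethylcyclohex-2-en-1-yl pyridine-2-carboxylate | O=C(O[C@H]1CCC(C)(C)C=C1C)c1ccccn1 | intermediate
14 | (4-bromobut-1-yn-1-yl)trimethylsilane | C[Si](C)(C)C#CCCBr | starting material
15 | [4-(trimethylsilyl)but-3-yn-1-yl]magnesium bromide | C[Si](C)(C)C#CCC[Mg]Br | intermediate
16 | [4-(trimethylsilyl)but-3-yn-1-yl]copper (MgBr2 complex) | C[Si](C)(C)C#CCC[Cu] | intermediate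
17 | trimethyl{4-[(1S)-2,6,6-trimethylcyclohex-2-en-1-yl]but-1-yn-1-yl}silane | C[Si](C)(C)C#CCC[C@@H]1C(C)=CCCC1(C)C | intermediate
18 | (6S)-6-(but-3-yn-1-yl)-1,5,5-trimethylcyclohex-1-ene | C#CCC[C@@H]1C(C)=CCCC1(C)C | intermediate
19 | dimethyl{(1E)-2-methyl-4-[(1S)-2,6,6-trimethylcyclohex-2-en-1-yl]but-1-en-1-yl}alane | C[Al](C)/C=C(\C)CC[C@@H]1C(C)=CCCC1(C)C | intermediate
20 | (6S)-6-[(3E)-4-iodo-3-methylbut-3-en-1-yl]-1,5,5-trimethylcyclohex-1-ene | I/C=C(\C)CC[C@@H]1C(C)=CCCC1(C)C | intermediate
21 | (2E,6E)-3,7-dimethyl-9-[(1S)-2,6,6-trimethylcyclohex-2-en-1-yl]nona-2,6-dien-1-yl (9Z,12Z,15Z)-octadeca-9,12,15-trienoate | CC/C=C\C/C=C\C/C=C\CCCCCCCC(=O)OC/C=C(\C)CC/C=C(\C)CC[C@@H]1C(C)=CCCC1(C)C | target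

Total step count: 12. Longest linear sequence: 7 steps (steps 1 to 6, then step 12). The ring-A arm takes 6 steps (steps 7 to 11, then step 12).

Steps most likely to fail

1. Step 12.
- Risk: Low-valent nickel may ionise the allylic ester. The C5 radical may also be lost through reduction, dimerisation or hydrogen abstraction at the bis-allylic positions before nickel captures it, so that cross-coupling is outrun.
- Fallback (sets out from 20, comes back at 21): a B-alkyl Suzuki–Miyaura union of the same two carbons, with the linolenate added last so that neither the allylic ester nor the triene meets a low-valent metal. Commercial (E)-3-methylpent-2-en-4-yn-1-ol is silylated (TBSCl, imidazole, DMF) to the enyne silyl ether F1. Semihydrogenation (H2, Pd/CaCO3 poisoned with Pb(OAc)2, quinoline) gives the dienyl silyl ether F2. Hydroboration at the terminal vinyl group with 9-BBN-H in THF gives the B-alkyl borane F3. Coupling of F3 with 20 (Pd(dppf)Cl2, AsPh3, Cs2CO3, DMF/H2O, rt) should form the C5–C6 bond with retention and give the diterpenyl silyl ether F4. Bu4NF in THF frees the diterpenol F5, and Steglich esterification of F5 with 4 gives 21.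

2. Step 9.
- Risk: Attack at the ring carbon flanked by the gem-dimethyl group may be too slow. Direct substitution at the carbinol carbon or loss of the picolinate by elimination would then take over, and both regiocontrol and chirality transfer would erode.
- Fallback (sets out from 10, comes back at 18): an intramolecular, suprafacial [3,3] chirality transfer in place of the intermolecular substitution. Compound 10 is reduced with the (S)-configured 2-methyl-CBS-oxazaborolidine and BH3·SMe2 to the (R)-allylic alcohol F6. Johnson–Claisen rearrangement (MeC(OEt)3, cat. EtCO2H, 140 °C) delivers the carbon on the face that bore oxygen and gives the homologous ethyl ester F7. LiAlH4 gives the primary alcohol F8, and an Appel reaction (I2, PPh3, imidazole) gives the primary iodide F9. Lithium acetylide–ethylenediamine complex in DMSO then gives 18.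

3. Step 7.
- Risk: Facial discrimination on the hindered enone may be incomplete, or uncatalysed borane reduction may compete. Either would lower the enantiomeric purity that every later step inherits.
- Fallback (sets out from 10, comes back at 11): resolution in place of asymmetric reduction. Luche reduction (NaBH4, CeCl3·7H2O, MeOH, 0 °C) gives the racemic allylic alcohol F10. A lipase-catalysed kinetic resolution (Burkholderia cepacia lipase, vinyl acetate, MTBE, rt) should acetylate the (R)-enantiomer to the (R)-acetate F11 and leave 11, which is separated by chromatography.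

Further compounds
F1 | step 12 | tert-butyl(dimethyl){[(2E)-3-methylpent-2-en-4-yn-1-yl]oxy}silane | C#C/C(C)=C/CO[Si](C)(C)C(C)(C)C
F2 | step 12 | tert-butyl(dimethyl){[(2E)-3-methylpenta-2,4-dien-1-yl]oxy}silane | C=C/C(C)=C/CO[Si](C)(C)C(C)(C)C
F3 | step 12 | 9-[(3E)-5-{[tert-butyl(dimethyl)silyl]oxy}-3-methylpent-3-en-1-yl]-9-borabicyclo[3.3.1]nonane | CC(C)(C)[Si](C)(C)OC/C=C(\C)CCB1C2CCCC1CCC2
F4 | step 12 | tert-butyl({(2E,6E)-3,7-dimethyl-9-[(1S)-2,6,6-trimethylcyclohex-2-en-1-yl]nona-2,6-dien-1-yl}oxy)dimethylsilane | CC(C)(C)[Si](C)(C)OC/C=C(\C)CC/C=C(\C)CC[C@@H]1C(C)=CCCC1(C)C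
F5 | step 12 | (2E,6E)-3,7-dimethyl-9-[(1S)-2,6,6-trimethylcyclohex-2-en-1-yl]nona-2,6-dien-1-ol | OC/C=C(\C)CC/C=C(\C)CC[C@@H]1C(C)=CCCC1(C)C
F6 | step 9 | (R)-2,4,4-trimethylcyclohex-2-en-1-ol | O[C@@H]1CCC(C)(C)C=C1C
F7 | step 9 | ethyl [(1S)-2,6,6-trimethylcyclohex-2-en-1-yl]acetate | CCOC(=O)C[C@@H]1C(C)=CCCC1(C)C
F8 | step 9 | 2-[(1S)-2,6,6-trimethylcyclohex-2-en-1-yl]ethan-1-ol | OCC[C@@H]1C(C)=CCCC1(C)C
F9 | step 9 | (6S)-6-(2-iodoethyl)-1,5,5-trimethylcyclohex-1-ene | ICC[C@@H]1C(C)=CCCC1(C)C
F10 | step 7 | racemic 2,4,4-trimethylcyclohex-2-en-1-ol | OC1CCC(C)(C)C=C1C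
F11 | step 7 | (R)-2,4,4-trimethylcyclohex-2-en-1-yl acetate | CC(=O)O[C@@H]1CCC(C)(C)C=C1C
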